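## Retrosynthetic overview

1. Last bond made: C3 of the dihydrobenzofuran to the diarylmethine carbon. A para-quinone methide from benzhydrol 23 (fragment 1) is attacked by hydroxystilbene–chalcone 30 (fragment 2), and the same operation closes O1–C2 of the dihydrobenzofuran.
2. Feature used: the methine carbon sits between two resorcinol rings and para to the 4-hydroxyl of its 2,4-dihydroxyphenyl ring, so it is a latent quinone-methide carbon. C3 is the β-carbon of a 4-oxygenated stilbene whose ring B oxygen (O1) is ortho to the styryl carbon and para to the enone, ready to close onto C2.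
3. Fragment 1: oxolane ring first (Evans syn-aldol/lactonisation, α-benzylation, lactol, Friedel–Crafts C-arylation), then Weinreb ketone, Vilsmeier formylation and aryl addition.
4. Fragment 2: Heck reaction (stilbene), then Claisen–Schmidt condensation (chalcone).
5. Ring order: oxolane (steps 2–6), then dihydrobenzofuran (step 16); global debenzylation last.

Key step: step 16

Assumption: the facial sense induced by the chiral phosphoric acid in step 16 cannot be predicted with confidence for this substrate pair. The acid is taken as the enantiomer that delivers the drawn configuration in a first screen.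

## Route

Step 1
Reactants: 1 (R)-4-benzyl-1,3-oxazolidin-2-one; 2 methyl 4-chloro-4-oxobutanoate
Product: 3 methyl 4-[(4R)-4-benzyl-2-oxo-1,3-oxazolidin-3-yl]-4-oxobutanoate
Conditions: n-BuLi, THF, −78 °C; then 2, −78 to 0 °C
Reagents that add atoms: none
Why: N-acylation of the lithiated oxazolidinone by the acid chloride (Evans imide formation) is faster than attack at the methyl ester; no new stereocentre.

Step 2
Reactants: 3 methyl 4-[(4R)-4-benzyl-2-oxo-1,3-oxazolidin-3-yl]-4-oxobutanoate; 4 4-(benzyloxy)benzaldehyde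
Product: 7 (4R)-4-benzyl-3-{[(2R,3R)-2-[4-(benzyloxy)phenyl]-5-oxooxolan-3-yl]carbonyl}-1,3-oxazolidin-2-one, via boron enolate 5 (not isolated), via syn-aldol adduct 6 (not isolated)
Conditions: Bu2BOTf, i-Pr2NEt, CH2Cl2, −78 to 0 °C; 4, −78 to 0 °C; MeOH, pH 7 buffer, H2O2, 0 °C; then PPTS (cat.), CH2Cl2, rt
Reagents that add atoms: none
Why: Evans syn-aldol reaction: the (Z)-boron enolate reacts through a Zimmerman–Traxler chair on the face left open by the (R)-benzyl group, which should set both new centres (3R,4R); the γ-hydroxy ester then lactonises to the trans lactone.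

Step 3
Reactants: 7 (4R)-4-benzyl-3-{[(2R,3R)-2-[4-(benzyloxy)phenyl]-5-oxooxolan-3-yl]carbonyl}-1,3-oxazolidin-2-one
Product: 8 (2R,3R)-2-[4-(benzyloxy)phenyl]-5-oxooxolane-3-carboxylic acid
Conditions: LiOH, H2O2, THF–H2O, 0 °C; Na2SO3; then HCl (aq) to pH 2
Reagents that add atoms: hydrogen peroxide, OO
Why: Hydroperoxide cleaves the exocyclic imide carbonyl selectively (auxiliary removal), and acidification re-closes any opened lactone; the stereocentres are not touched.

Step 4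
Reactants: 8 (2R,3R)-2-[4-(benzyloxy)phenyl]-5-oxooxolane-3-carboxylic acid; 9 1-(benzyloxy)-4-(bromomethyl)benzene
Product: 10 (2R,3R,4R)-4-[4-(benzyloxy)benzyl]-2-[4-(benzyloxy)phenyl]-5-oxooxolane-3-carboxylic acid
Conditions: NaHMDS (2.2 equiv), THF, −78 °C; 9, −78 to −40 °C; HCl (aq)
Reagents that add atoms: none
Why: Dianion alkylation of a paraconic acid: the lactone enolate should be benzylated anti to the neighbouring carboxylate, as in the known α-methylation of such acids, giving the all-trans (4R) product.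

Step 5
Reactants: 10 (2R,3R,4R)-4-[4-(benzyloxy)benzyl]-2-[4-(benzyloxy)phenyl]-5-oxooxolane-3-carboxylic acid
Product: 11 (2R,3R,4R)-4-[4-(benzyloxy)benzyl]-2-[4-(benzyloxy)phenyl]-5-hydroxyoxolane-3-carboxylic acid (both C5 epimers)
Conditions: i-Bu2AlH (3 equiv), CH2Cl2, −78 °C; aq potassium sodium tartrate, then citric acid
Reagents that add atoms: none
Why: Partial reduction of a lactone to the lactol at −78 °C; the first equivalent of hydride turns the acid into an aluminium carboxylate that should not be reduced at this temperature, and the anomeric centre is lost in step 6.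

Step 6
Reactants: 11 (2R,3R,4R)-4-[4-(benzyloxy)benzyl]-2-[4-(benzyloxy)phenyl]-5-hydroxyoxolane-3-carboxylic acid; 12 1,3-bis(benzyloxy)benzene
Product: 13 (2R,3R,4R,5R)-4-[4-(benzyloxy)benzyl]-2-[4-(benzyloxy)phenyl]-5-[2,4-bis(benzyloxy)phenyl]oxolane-3-carboxylic acid
Conditions: 12 (3 equiv), BF3·OEt2, CH2Cl2, −40 to 0 °C
Reagents that add atoms: none
Why: Friedel–Crafts C-arylation of the cyclic oxocarbenium ion at C4 of the resorcinol diether; attack anti to the adjacent benzyl group, backed by reversible ionisation of the electron-rich 2-aryl ether, should give the all-trans (5R) oxolane.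

Step 7
Reactants: 13 (2R,3R,4R,5R)-4-[4-(benzyloxy)benzyl]-2-[4-(benzyloxy)phenyl]-5-[2,4-bis(benzyloxy)phenyl]oxolane-3-carboxylic acid
Product: 14 (2R,3R,4R,5R)-4-[4-(benzyloxy)benzyl]-2-[4-(benzyloxy)phenyl]-5-[2,4-bis(benzyloxy)phenyl]-N-methoxy-N-methyloxolane-3-carboxamide
Conditions: MeNH(OMe)·HCl, EDC·HCl, HOBt, i-Pr2NEt, CH2Cl2, 0 °C to rt
Reagents that add atoms: N,O-dimethylhydroxylamine hydrochloride, CNOC.Cl
Why: Carbodiimide amide coupling to the Weinreb amide; no stereocentre is formed and the α-centre stays in its favoured trans arrangement.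

Step 8
Reactants: 14 (2R,3R,4R,5R)-4-[4-(benzyloxy)benzyl]-2-[4-(benzyloxy)phenyl]-5-[2,4-bis(benzyloxy)phenyl]-N-methoxy-N-methyloxolane-3-carboxamide; 15 1-bromo-2,4-bis(benzyloxy)benzene
Product: 17 [2,4-bis(benzyloxy)phenyl]{(2R,3R,4R,5R)-4-[4-(benzyloxy)benzyl]-2-[4-(benzyloxy)phenyl]-5-[2,4-bis(benzyloxy)phenyl]oxolan-3-yl}methanone, via aryllithium 16 (not isolated)
Conditions: 15 (2.2 equiv), n-BuLi, THF, −78 °C; then 14, −78 to −20 °C; H2O
Reagents that add atoms: none
Why: Weinreb ketone synthesis: the aryllithium from bromine–lithium exchange adds once because the chelated tetrahedral intermediate survives until work-up; no new stereocentre.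

Step 9
Reactants: 17 [2,4-bis(benzyloxy)phenyl]{(2R,3R,4R,5R)-4-[4-(benzyloxy)benzyl]-2-[4-(benzyloxy)phenyl]-5-[2,4-bis(benzyloxy)phenyl]oxolan-3-yl}methanone
Product: 19 2,4-bis(benzyloxy)-5-{(2R,3R,4R,5R)-4-[2,4-bis(benzyloxy)benzoyl]-3-[4-(benzyloxy)benzyl]-5-[4-(benzyloxy)phenyl]oxolan-2-yl}benzaldehyde, via iminium chloride 18 (not isolated)
Conditions: POCl3, DMF, 0 °C to rt; then ice–water
Reagents that add atoms: N,N-dimethylformamide, CN(C)C=O; water, O
Why: Vilsmeier–Haack formylation at the one open position ortho/para to both benzyloxy groups of the most electron-rich ring; the acyl-deactivated resorcinol ring and the mono-oxygenated rings should not react with this weak electrophile.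

Step 10
Reactants: 20 3-(benzyloxy)phenol
Product: 21 3-(benzyloxy)-4-bromophenol
Conditions: NBS, MeCN, −20 to 0 °C
Reagents that add atoms: N-bromosuccinimide, O=C1CCC(=O)N1Br
Why: Electrophilic aromatic bromination para to the free hydroxyl, the stronger activating group.

Step 11
Reactants: 19 2,4-bis(benzyloxy)-5-{(2R,3R,4R,5R)-4-[2,4-bis(benzyloxy)benzoyl]-3-[4-(benzyloxy)benzyl]-5-[4-(benzyloxy)phenyl]oxolan-2-yl}benzaldehyde; 21 3-(benzyloxy)-4-bromophenol
Product: 23 [2-(benzyloxy)-4-hydroxyphenyl](2,4-bis(benzyloxy)-5-{(2R,3R,4R,5R)-4-[2,4-bis(benzyloxy)benzoyl]-3-[4-(benzyloxy)benzyl]-5-[4-(benzyloxy)phenyl]oxolan-2-yl}phenyl)methanol (both carbinol epimers), via dilithio reagent 22 (not isolated)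
Conditions: 21 (1.5 equiv), n-BuLi (1.5 equiv), THF, −78 °C; t-BuLi (3.0 equiv), −78 °C; then 19, −78 to −60 °C; H2O
Reagents that add atoms: none
Why: 1,2-Addition of an aryllithium (phenoxide-bearing dianion from bromine–lithium exchange) to the aldehyde, which should be much faster than addition to the hindered, α-branched, electron-rich aryl ketone; the carbinol centre is ionised in step 16, so its configuration does not matter.

Step 12
Reactants: 24 3-bromo-4-hydroxybenzaldehyde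
Product: 25 3-bromo-4-(methoxymethoxy)benzaldehyde
Conditions: MOMCl, i-Pr2NEt, CH2Cl2, 0 °C to rt
Reagents that add atoms: chloromethyl methyl ether, COCCl
Why: O-Alkylation of the phenol (MOM ether formation) keeps the phenoxide from deactivating the aldehyde in step 14.

Step 13
Reactants: 25 3-bromo-4-(methoxymethoxy)benzaldehyde; 26 1-(benzyloxy)-4-ethenylbenzene
Product: 27 3-{(E)-2-[4-(benzyloxy)phenyl]ethenyl}-4-(methoxymethoxy)benzaldehyde
Conditions: Pd(OAc)2 (5 mol %), P(o-tolyl)3 (10 mol %), Et3N, DMF, 100 °C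
Reagents that add atoms: none
Why: Mizoroki–Heck reaction: oxidative addition of zerovalent palladium to the aryl bromide, syn insertion of the styrene and syn β-hydride elimination should give the (E)-stilbene.

Step 14
Reactants: 27 3-{(E)-2-[4-(benzyloxy)phenyl]ethenyl}-4-(methoxymethoxy)benzaldehyde; 28 1-[2,4-bis(benzyloxy)phenyl]ethan-1-one
Product: 29 (E)-3-[3-{(E)-2-[4-(benzyloxy)phenyl]ethenyl}-4-(methoxymethoxy)phenyl]-1-[2,4-bis(benzyloxy)phenyl]prop-2-en-1-one
Conditions: KOH, EtOH–THF, rt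
Reagents that add atoms: none
Why: Claisen–Schmidt aldol condensation; E1cB dehydration gives the (E)-enone, and the benzylated 2'-oxygen prevents flavanone closure.

Step 15
Reactants: 29 (E)-3-[3-{(E)-2-[4-(benzyloxy)phenyl]ethenyl}-4-(methoxymethoxy)phenyl]-1-[2,4-bis(benzyloxy)phenyl]prop-2-en-1-one
Product: 30 (E)-3-[3-{(E)-2-[4-(benzyloxy)phenyl]ethenyl}-4-hydroxyphenyl]-1-[2,4-bis(benzyloxy)phenyl]prop-2-en-1-one
Conditions: HCl (2 M aq), MeOH–THF, 45 °C
Reagents that add atoms: none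
Why: Acid-catalysed cleavage of the aryl MOM acetal, the standard deprotection for hydroxychalcones; benzyl ethers and both alkenes should survive dilute acid.

Step 16
Reactants: 23 [2-(benzyloxy)-4-hydroxyphenyl](2,4-bis(benzyloxy)-5-{(2R,3R,4R,5R)-4-[2,4-bis(benzyloxy)benzoyl]-3-[4-(benzyloxy)benzyl]-5-[4-(benzyloxy)phenyl]oxolan-2-yl}phenyl)methanol; 30 (E)-3-[3-{(E)-2-[4-(benzyloxy)phenyl]ethenyl}-4-hydroxyphenyl]-1-[2,4-bis(benzyloxy)phenyl]prop-2-en-1-one
Product: 32 decabenzyl ether of isolophirachalcone with (2R,3R)-dihydrobenzofuran and (R)-methine and (2R,3R,4R,5R)-oxolane configuration (only the 4-hydroxyl of the methine-bound 2-benzyloxyphenyl ring is free), via para-quinone methide 31 (not isolated)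
Conditions: 3,3'-bis(2,4,6-triisopropylphenyl)-1,1'-binaphthyl-2,2'-diyl hydrogen phosphate (10 mol %, enantiomer giving 32), 5 Å molecular sieves, CH2Cl2, 0 °C to rt; 23 added slowly to 30 (2 equiv)
Reagents that add atoms: none
Why: Proposed new method: the acid dehydrates 23 to para-quinone methide 31, whose exocyclic carbon (the future methine) is attacked by C3 of the stilbene in 30 in a 1,6-addition, and the 4-benzyloxybenzyl cation formed at C2 is captured by the ring B phenol oxygen, so the C3–methine bond and the O1–C2 bond form in one operation. The closest known reaction types are chiral-phosphoric-acid-catalysed 1,6-additions of carbon nucleophiles to para-quinone methides generated in situ from 4-hydroxybenzhydrols, and the acid-mediated cyclisation of 2-hydroxystilbenes to 2-aryl-2,3-dihydrobenzofurans. The furan ring closes by 5-exo-trig attack of the phenol oxygen on the benzylic cation, whose quinoid C=C is exocyclic to the new ring. The C2/C3 trans relation should follow from reversible closure onto the stabilised C2 cation (thermodynamic control, aryl and diarylmethyl groups anti), while C3 and the methine are set together in the C–C bond-forming event inside the hydrogen-bonded assembly in which the phosphate binds the quinone-methide oxygen and the phenol of 30 (catalyst control, to be matched with the remote oxolane centres). The step needs regioselectivity for attack through C3 and not C2, secured by the 4-benzyloxyphenyl donor on C2 and by the enone para to the ring B oxygen, which detunes that phenol as a donor. It also needs furan and not chroman closure, secured because both ortho oxygens of the two resorcinol rings are benzylated, so the only free hydroxyl that can reach C2 is that of ring B; slow addition of 23 to excess 30 should hold down self-alkylation.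

Step 17
Reactants: 32 decabenzyl ether of isolophirachalcone
Product: 33 isolophirachalcone, (E)-1-(2,4-dihydroxyphenyl)-3-{(2R,3R)-3-[(R)-(2,4-dihydroxyphenyl)(2,4-dihydroxy-5-{(2R,3R,4R,5R)-4-(2,4-dihydroxybenzoyl)-3-(4-hydroxybenzyl)-5-(4-hydroxyphenyl)oxolan-2-yl}phenyl)methyl]-2-(4-hydroxyphenyl)-2,3-dihydro-1-benzofuran-5-yl}prop-2-en-1-one
Conditions: BCl3 (excess), pentamethylbenzene, CH2Cl2, −78 °C; MeOH quench
Reagents that add atoms: none
Why: Lewis-acid debenzylation with a non-basic cation scavenger at low temperature, which spares the enone that hydrogenolysis would reduce; no stereocentre is formed, and any reversible opening of the benzylic ethers should return the all-trans rings.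

## Compound list

1 | (R)-4-benzyl-1,3-oxazolidin-2-one | O=C1OC[C@@H](Cc2ccccc2)N1 | starting material
2 | methyl 4-chloro-4-oxobutanoate | COC(=O)CCC(Cl)=O | starting material
3 | methyl 4-[(4R)-4-benzyl-2-oxo-1,3-oxazolidin-3-yl]-4-oxobutanoate | COC(=O)CCC(=O)N1C(=O)OC[C@H]1Cc1ccccc1 | intermediate
4 | 4-(benzyloxy)benzaldehyde | O=Cc1ccc(OCc2ccccc2)cc1 | starting material
5 | (Z)-dibutylboron enolate of 3 | CCCCB(CCCC)O/C(N1C(=O)OC[C@H]1Cc1ccccc1)=C\CC(=O)OC | intermediate
6 | methyl (3R,4R)-3-{[(4R)-4-benzyl-2-oxo-1,3-oxazolidin-3-yl]carbonyl}-4-[4-(benzyloxy)phenyl]-4-hydroxybutanoate | COC(=O)C[C@@H](C(=O)N1C(=O)OC[C@H]1Cc1ccccc1)[C@@H](O)c1ccc(OCc2ccccc2)cc1 | intermediate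
7 | (4R)-4-benzyl-3-{[(2R,3R)-2-[4-(benzyloxy)phenyl]-5-oxooxolan-3-yl]carbonyl}-1,3-oxazolidin-2-one | O=C1O[C@@H](c2ccc(OCc3ccccc3)cc2)[C@H](C(=O)N2C(=O)OC[C@H]2Cc2ccccc2)C1 | intermediate
8 | (2R,3R)-2-[4-(benzyloxy)phenyl]-5-oxooxolane-3-carboxylic acid | O=C1O[C@@H](c2ccc(OCc3ccccc3)cc2)[C@H](C(=O)O)C1 | intermediate
9 | 1-(benzyloxy)-4-(bromomethyl)benzene | BrCc1ccc(OCc2ccccc2)cc1 | starting material
10 | (2R,3R,4R)-4-[4-(benzyloxy)benzyl]-2-[4-(benzyloxy)phenyl]-5-oxooxolane-3-carboxylic acid | O=C1O[C@@H](c2ccc(OCc3ccccc3)cc2)[C@H](C(=O)O)[C@H]1Cc1ccc(OCc2ccccc2)cc1 | intermediate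
11 | (2R,3R,4R)-4-[4-(benzyloxy)benzyl]-2-[4-(benzyloxy)phenyl]-5-hydroxyoxolane-3-carboxylic acid, both C5 epimers | OC1O[C@@H](c2ccc(OCc3ccccc3)cc2)[C@H](C(=O)O)[C@H]1Cc1ccc(OCc2ccccc2)cc1 | intermediate
12 | 1,3-bis(benzyloxy)benzene | c1ccc(COc2cccc(OCc3ccccc3)c2)cc1 | starting material
13 | (2R,3R,4R,5R)-4-[4-(benzyloxy)benzyl]-2-[4-(benzyloxy)phenyl]-5-[2,4-bis(benzyloxy)phenyl]oxolane-3-carboxylic acid | C(c1ccccc1)Oc1ccc([C@@H]2O[C@@H](c3ccc(OCc4ccccc4)cc3)[C@H](C(=O)O)[C@H]2Cc2ccc(OCc3ccccc3)cc2)c(OCc2ccccc2)c1 | intermediate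
14 | (2R,3R,4R,5R)-4-[4-(benzyloxy)benzyl]-2-[4-(benzyloxy)phenyl]-5-[2,4-bis(benzyloxy)phenyl]-N-methoxy-N-methyloxolane-3-carboxamide | C(c1ccccc1)Oc1ccc([C@@H]2O[C@@H](c3ccc(OCc4ccccc4)cc3)[C@H](C(=O)N(C)OC)[C@H]2Cc2ccc(OCc3ccccc3)cc2)c(OCc2ccccc2)c1 | intermediate
15 | 1-bromo-2,4-bis(benzyloxy)benzene | Brc1ccc(OCc2ccccc2)cc1OCc1ccccc1 | starting material
16 | [2,4-bis(benzyloxy)phenyl]lithium | [Li]c1ccc(OCc2ccccc2)cc1OCc1ccccc1 | intermediate
17 | [2,4-bis(benzyloxy)phenyl]{(2R,3R,4R,5R)-4-[4-(benzyloxy)benzyl]-2-[4-(benzyloxy)phenyl]-5-[2,4-bis(benzyloxy)phenyl]oxolan-3-yl}methanone | C(c1ccccc1)Oc1ccc([C@@H]2O[C@@H](c3ccc(OCc4ccccc4)cc3)[C@H](C(=O)c3ccc(OCc4ccccc4)cc3OCc3ccccc3)[C@H]2Cc2ccc(OCc3ccccc3)cc2)c(OCc2ccccc2)c1 | intermediate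
18 | N,N-dimethyliminium chloride of aldehyde 19 | C[N+](C)=Cc1cc([C@@H]2O[C@@H](c3ccc(OCc4ccccc4)cc3)[C@H](C(=O)c3ccc(OCc4ccccc4)cc3OCc3ccccc3)[C@H]2Cc2ccc(OCc3ccccc3)cc2)c(OCc2ccccc2)cc1OCc1ccccc1.[Cl-] | intermediate
19 | 2,4-bis(benzyloxy)-5-{(2R,3R,4R,5R)-4-[2,4-bis(benzyloxy)benzoyl]-3-[4-(benzyloxy)benzyl]-5-[4-(benzyloxy)phenyl]oxolan-2-yl}benzaldehyde | O=Cc1cc([C@@H]2O[C@@H](c3ccc(OCc4ccccc4)cc3)[C@H](C(=O)c3ccc(OCc4ccccc4)cc3OCc3ccccc3)[C@H]2Cc2ccc(OCc3ccccc3)cc2)c(OCc2ccccc2)cc1OCc1ccccc1 | intermediate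
20 | 3-(benzyloxy)phenol | Oc1cccc(OCc2ccccc2)c1 | starting material
21 | 3-(benzyloxy)-4-bromophenol | Oc1ccc(Br)c(OCc2ccccc2)c1 | intermediate
22 | lithium 3-(benzyloxy)-4-lithiophenoxide | [Li]Oc1ccc([Li])c(OCc2ccccc2)c1 | intermediate
23 | [2-(benzyloxy)-4-hydroxyphenyl](2,4-bis(benzyloxy)-5-{(2R,3R,4R,5R)-4-[2,4-bis(benzyloxy)benzoyl]-3-[4-(benzyloxy)benzyl]-5-[4-(benzyloxy)phenyl]oxolan-2-yl}phenyl)methanol, both carbinol epimers | OC(c1ccc(O)cc1OCc1ccccc1)c1cc([C@@H]2O[C@@H](c3ccc(OCc4ccccc4)cc3)[C@H](C(=O)c3ccc(OCc4ccccc4)cc3OCc3ccccc3)[C@H]2Cc2ccc(OCc3ccccc3)cc2)c(OCc2ccccc2)cc1OCc1ccccc1 | intermediate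
24 | 3-bromo-4-hydroxybenzaldehyde | O=Cc1ccc(O)c(Br)c1 | starting material
25 | 3-bromo-4-(methoxymethoxy)benzaldehyde | COCOc1ccc(C=O)cc1Br | intermediate
26 | 1-(benzyloxy)-4-ethenylbenzene | C=Cc1ccc(OCc2ccccc2)cc1 | starting material
27 | 3-{(E)-2-[4-(benzyloxy)phenyl]ethenyl}-4-(methoxymethoxy)benzaldehyde | COCOc1ccc(C=O)cc1/C=C/c1ccc(OCc2ccccc2)cc1 | intermediate
28 | 1-[2,4-bis(benzyloxy)phenyl]ethan-1-one | CC(=O)c1ccc(OCc2ccccc2)cc1OCc1ccccc1 | starting material
29 | (E)-3-[3-{(E)-2-[4-(benzyloxy)phenyl]ethenyl}-4-(methoxymethoxy)phenyl]-1-[2,4-bis(benzyloxy)phenyl]prop-2-en-1-one | COCOc1ccc(/C=C/C(=O)c2ccc(OCc3ccccc3)cc2OCc2ccccc2)cc1/C=C/c1ccc(OCc2ccccc2)cc1 | intermediate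
30 | (E)-3-[3-{(E)-2-[4-(benzyloxy)phenyl]ethenyl}-4-hydroxyphenyl]-1-[2,4-bis(benzyloxy)phenyl]prop-2-en-1-one | Oc1ccc(/C=C/C(=O)c2ccc(OCc3ccccc3)cc2OCc2ccccc2)cc1/C=C/c1ccc(OCc2ccccc2)cc1 | intermediate
31 | 3-(benzyloxy)-4-[(2,4-bis(benzyloxy)-5-{(2R,3R,4R,5R)-4-[2,4-bis(benzyloxy)benzoyl]-3-[4-(benzyloxy)benzyl]-5-[4-(benzyloxy)phenyl]oxolan-2-yl}phenyl)methylidene]cyclohexa-2,5-dien-1-one (para-quinone methide, either alkene geometry) | O=C1C=CC(=Cc2cc([C@@H]3O[C@@H](c4ccc(OCc5ccccc5)cc4)[C@H](C(=O)c4ccc(OCc5ccccc5)cc4OCc4ccccc4)[C@H]3Cc3ccc(OCc4ccccc4)cc3)c(OCc3ccccc3)cc2OCc2ccccc2)C(OCc2ccccc2)=C1 | intermediate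
32 | decabenzyl ether of isolophirachalcone: (E)-1-[2,4-bis(benzyloxy)phenyl]-3-{(2R,3R)-3-[(R)-[2-(benzyloxy)-4-hydroxyphenyl](2,4-bis(benzyloxy)-5-{(2R,3R,4R,5R)-4-[2,4-bis(benzyloxy)benzoyl]-3-[4-(benzyloxy)benzyl]-5-[4-(benzyloxy)phenyl]oxolan-2-yl}phenyl)methyl]-2-[4-(benzyloxy)phenyl]-2,3-dihydro-1-benzofuran-5-yl}prop-2-en-1-one | O=C(/C=C/c1ccc2c(c1)[C@@H]([C@H](c1ccc(O)cc1OCc1ccccc1)c1cc([C@@H]3O[C@@H](c4ccc(OCc5ccccc5)cc4)[C@H](C(=O)c4ccc(OCc5ccccc5)cc4OCc4ccccc4)[C@H]3Cc3ccc(OCc4ccccc4)cc3)c(OCc3ccccc3)cc1OCc1ccccc1)[C@H](c1ccc(OCc3ccccc3)cc1)O2)c1ccc(OCc2ccccc2)cc1OCc1ccccc1 | intermediate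
33 | isolophirachalcone | O=C(/C=C/c1ccc2c(c1)[C@@H]([C@H](c1ccc(O)cc1O)c1cc([C@@H]3O[C@@H](c4ccc(O)cc4)[C@H](C(=O)c4ccc(O)cc4O)[C@H]3Cc3ccc(O)cc3)c(O)cc1O)[C@H](c1ccc(O)cc1)O2)c1ccc(O)cc1O | target

## Count and risks

Total steps: 17. Longest linear sequence: 12 steps (steps 1–9, 11, 16, 17).

**Step 16 (key step).** The quinone methide may be consumed by self-alkylation at the electron-rich rings of a second molecule. The face selection at C3 and the methine may be poor if catalyst and remote oxolane centres are mismatched. Proton-initiated cyclisation of 30 alone may compete. Fallback with known chemistry, setting out from 23 and 29 and returning at 32: 23 and the MOM-protected stilbene 29 are combined with diphenyl hydrogen phosphate (10 mol %) in CH2Cl2 at 0 °C. The quinone methide 31 adds to C3 of the stilbene and the C2 cation loses the C3 proton, the known acid-catalysed 1,6-addition/alkenylation of a styrene, to give triaryl alkene F1. HCl in MeOH–THF (45–60 °C) then removes the MOM group to give phenol F2 and closes the ring by the known acid-mediated cyclisation of 2-hydroxystilbenes (protonation at C3, capture at C2, trans under thermodynamic control), returning to 32. The methine epimers would be separated by chromatography. If the MOM oxygen intercepts the cation directly, 32 forms at once.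

**Step 11.** The aryllithium may also add to or enolise the aryl ketone, and bromine–lithium exchange on the phenoxide may be incomplete. Fallback, setting out from 21 and returning at 23: 21 is silylated (i-Pr3SiCl, imidazole, DMF) to silyl ether F3. Mg turnings (THF, 50 °C) convert it into Grignard reagent F4, which adds to aldehyde 19 at −78 °C with the better aldehyde-over-ketone discrimination of a magnesium reagent to give carbinol F5. Bu4NF buffered with AcOH (THF, 0 °C) frees the phenol and gives 23.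

**Step 5.** Over-reduction of the lactol to the diol and partial reduction of the carboxylate may occur. Fallback, setting out from 10 and returning at 13: 10 is deprotonated (LiHMDS, 1 equiv, THF, −78 °C) and treated with aryllithium 16, which adds to the lactone carbonyl to give hemiketal F6 (in equilibrium with the hydroxy ketone). Et3SiH and BF3·OEt2 (CH2Cl2, −78 to 0 °C) reduce the aryl-stabilised oxocarbenium ion (ionic hydrogenation), and the Lewis acid equilibrates the electron-rich 2-aryl ether to the all-trans isomer 13.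

## Further compounds

F1 | step 16 | (E)-3-[3-{1-[4-(benzyloxy)phenyl]-3-[2-(benzyloxy)-4-hydroxyphenyl]-3-(2,4-bis(benzyloxy)-5-{(2R,3R,4R,5R)-4-[2,4-bis(benzyloxy)benzoyl]-3-[4-(benzyloxy)benzyl]-5-[4-(benzyloxy)phenyl]oxolan-2-yl}phenyl)prop-1-en-2-yl}-4-(methoxymethoxy)phenyl]-1-[2,4-bis(benzyloxy)phenyl]prop-2-en-1-one (new alkene geometry and methine configuration not defined) | COCOc1ccc(/C=C/C(=O)c2ccc(OCc3ccccc3)cc2OCc2ccccc2)cc1C(=Cc1ccc(OCc2ccccc2)cc1)C(c1ccc(O)cc1OCc1ccccc1)c1cc([C@@H]2O[C@@H](c3ccc(OCc4ccccc4)cc3)[C@H](C(=O)c3ccc(OCc4ccccc4)cc3OCc3ccccc3)[C@H]2Cc2ccc(OCc3ccccc3)cc2)c(OCc2ccccc2)cc1OCc1ccccc1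
F2 | step 16 | phenol corresponding to F1 (MOM group removed) | Oc1ccc(/C=C/C(=O)c2ccc(OCc3ccccc3)cc2OCc2ccccc2)cc1C(=Cc1ccc(OCc2ccccc2)cc1)C(c1ccc(O)cc1OCc1ccccc1)c1cc([C@@H]2O[C@@H](c3ccc(OCc4ccccc4)cc3)[C@H](C(=O)c3ccc(OCc4ccccc4)cc3OCc3ccccc3)[C@H]2Cc2ccc(OCc3ccccc3)cc2)c(OCc2ccccc2)cc1OCc1ccccc1
F3 | step 11 | [3-(benzyloxy)-4-bromophenoxy]tri(propan-2-yl)silane | CC(C)[Si](Oc1ccc(Br)c(OCc2ccccc2)c1)(C(C)C)C(C)C
F4 | step 11 | {2-(benzyloxy)-4-[tri(propan-2-yl)silyloxy]phenyl}magnesium bromide | CC(C)[Si](Oc1ccc([Mg]Br)c(OCc2ccccc2)c1)(C(C)C)C(C)C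
F5 | step 11 | 4-O-tri(propan-2-yl)silyl ether of carbinol 23, both carbinol epimers | OC(c1ccc(O[Si](C(C)C)(C(C)C)C(C)C)cc1OCc1ccccc1)c1cc([C@@H]2O[C@@H](c3ccc(OCc4ccccc4)cc3)[C@H](C(=O)c3ccc(OCc4ccccc4)cc3OCc3ccccc3)[C@H]2Cc2ccc(OCc3ccccc3)cc2)c(OCc2ccccc2)cc1OCc1ccccc1
F6 | step 5 | (2R,3R,4R)-4-[4-(benzyloxy)benzyl]-2-[4-(benzyloxy)phenyl]-5-[2,4-bis(benzyloxy)phenyl]-5-hydroxyoxolane-3-carboxylic acid, both C5 epimers | OC1(c2ccc(OCc3ccccc3)cc2OCc2ccccc2)O[C@@H](c2ccc(OCc3ccccc3)cc2)[C@H](C(=O)O)[C@H]1Cc1ccc(OCc2ccccc2)cc1
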